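**Catalyst clock.** If the west and east readings fell on one curve once each time was multiplied by the catalyst charge, the asked flask could be read from that curve, so I tried that first.

| flask | starting material | coupling partner | second substrate | protic impurity | free catalyst | remark | time |
|---|---|---|---|---|---|---|---|
| west | 20 mM | 16 mM | 20 mM | 4 mM | 0.095 mM | run made earlier |  |
| east | 20 mM | 16 mM | 20 mM | 4 mM | 0.38 mM | run made earlier |  |
| flask | 20 mM | 16.0 mM | 20.0 mM | 4.00 mM | 0.19 mM |  | 15 d |

| run | time / d | target / % |
|---|---|---|
| west | 0.167 | 13 |
| west | 0.417 | 24 |
| west | 0.833 | 26 |
| west | 1.67 | 29 |
| west | 4.00 | 26 |
| west | 10.0 | 25 |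
| east | 0.167 | 27 |
| east | 0.417 | 29 |
| east | 0.833 | 29 |
| east | 1.67 | 24 |
| east | 4.00 | 23 |
| east | 10.0 | 21 |

(readings scatter by 1.5 percentage points)

- the moment within 15 d at which there is most target
- the amount of target, in percent of the starting material charged, at that time



**Catalyst setting.** By hand, more catalyst should bring the top earlier and leave its height alone. The runs did that: west read 29 % at 1.67 d, east 29 % at 0.417 d. West gave 13.7 M·s and east 13.7 M·s of what I called the top dose, the catalyst charge times the time of the first highest reading. Dividing by the flask's charge gave a first answer of 0.835 d.

**Second round.** I put that answer back among the readings. East still read 29 % at twice that dose, so the top of the east run read flat. I committed to 0.835 d, with a height within 1.5 percentage points of 29 %.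

**Time setting.** By hand, waiting past the top should lose target. The flask's end dose, 246 M·s, lay above west's last 82.1 M·s and below east's last 328 M·s. Those readings had fallen to 25 % and 21 %.

**The forecast.** It gave 1 d and 28.5 %, reasoning that “its clock runs twice as fast as west and half as fast as east”. My time was earlier than its time.

    second substrate + coupling partner + free catalyst → free catalyst + second product (k = 19.9 /M²/s)
    second substrate + free catalyst → spent catalyst (k = 3.14 × 10⁻⁴ /M/s)
    target + free catalyst ⇌ isomer of the product + free catalyst, rate k3*[free catalyst]*[target] forward; the back reaction follows from the equilibrium constant (K = 0.590, k = 0.00772 /M/s)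
    starting material + coupling partner + free catalyst → free catalyst + target (k = 11.2 /M²/s)
    starting material + protic impurity → quenched substrate (k = 0.00119 /M/s)

**The flask.** The flask reached its top at 0.691 d, with 28.2 % of target, so the forecast's height held and its time was late by a factor of 1.45. The top dose of 13.7 M·s, divided by the flask's charge, had given 0.835 d, earlier than 0.864 d, when the flask still held 28.1 %. A neighbour charged with 16 mM of protic impurity had the same catalyst charge, so the top dose gave it the same 0.835 d, and its highest target was 25.7 %.

All runs are calculated for an exercise, noise included.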